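**Retrosynthetic overview**
1. The target is the all-trans tetrahydrofuran (O1, C2–C5) with ArCH at C2 and C5 and CH2OH on C3 and C4. Both CH2OH groups come from methyl esters by LiAlH4 in the last step, which also frees the last phenol.
2. C4 and C5 are saturated late, by ionic hydrogenation of the C4=C5 push–pull enol ether of a trans-2,3-dihydrofuran; C3 is the acid-stable anchor.
3. Key disconnection, (4+1): C2 is a one-carbon ArCH unit bonded to O1 and C3 and comes from a chiral benzylic sulfonium ylide. O1–C5–C4–C3 is the oxadiene (ketone O, ketone C, α-C, β-C) of a 2-aroylbutenedioate that already carries both future CH2OH carbons as esters. Bonds formed: C2–C3 and O1–C2.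
4. The acceptor comes from O-MOM acetovanillone (Claisen methoxycarbonylation, Knoevenagel with methyl glyoxylate). The ylide precursor comes from O-pivaloyl vanillin (reduction, bromination) and (2R,5R)-2,5-dimethylthiolane, made from (2S,5S)-hexane-2,5-diol.
5. Ring order: the only ring, the oxolane, is closed in the key step.

Key step: step 10

Assumption (sense of induction): the (2R,5R)-thiolanium benzylide is taken to bond to the Michael acceptor on the same ylide face as it does to aldehydes, which after invertive closure gives the (2R) centre; if the sense proves opposite, the (2S,5S)-thiolane from (2R,5R)-hexane-2,5-diol is used.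

Remark (protecting groups): the two phenols are protected differently on purpose. The ylide-derived aryl group carries a pivalate so that the benzylic C2–O1 bond cannot ionise in the acid of step 11. The acceptor-derived aryl group carries a MOM ether that falls off there, so that only C5 is activated.

**Step 1**
Reactants: 1 acetovanillone
Product: 2 1-[3-methoxy-4-(methoxymethoxy)phenyl]ethanone
Conditions: MOMCl, iPr2NEt, CH2Cl2, 0 °C → rt
Reagents that add atoms: chloromethyl methyl ether, COCCl
Why: Williamson-type O-alkylation of the phenol with the α-chloro ether gives a MOM acetal that is inert to NaH, amine and carbonate bases and is meant to leave in the acid of step 11.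

**Step 2**
Reactants: 2 1-[3-methoxy-4-(methoxymethoxy)phenyl]ethanone
Product: 3 methyl 3-[3-methoxy-4-(methoxymethoxy)phenyl]-3-oxopropanoate
Conditions: NaH, (MeO)2CO, THF, reflux; AcOH quench
Reagents that add atoms: dimethyl carbonate, COC(=O)OC
Why: Crossed Claisen condensation, in which the ketone enolate is C-methoxycarbonylated and the equilibrium is pulled over by deprotonation of the β-keto ester formed.

**Step 3**
Reactants: 3 methyl 3-[3-methoxy-4-(methoxymethoxy)phenyl]-3-oxopropanoate; 4 methyl glyoxylate
Product: 5 dimethyl (E)-2-[3-methoxy-4-(methoxymethoxy)benzoyl]but-2-enedioate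
Conditions: piperidine (10 mol %), AcOH (10 mol %), 4 Å MS, toluene, rt → 50 °C (4 in excess, 3 added slowly)
Reagents that add atoms: none
Why: Knoevenagel condensation, in which the enol of 3 adds to the amine-activated aldehyde of 4 and the aldol adduct dehydrates by E1cB to the tri-acceptor alkene; an E/Z mixture is acceptable (E drawn) because C3–C4 becomes a freely rotating single bond in step 10, and excess 4 with slow addition of 3 suppresses Michael addition of a second molecule of 3.

**Step 4**
Reactants: 6 vanillin
Product: 7 4-formyl-2-methoxyphenyl pivalate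
Conditions: PivCl, Et3N, DMAP (cat.), CH2Cl2, 0 °C → rt
Reagents that add atoms: pivaloyl chloride, CC(C)(C)C(Cl)=O
Why: DMAP-catalysed O-acylation of the phenol gives a pivalate that survives borohydride, PBr3, carbonate base and TFA, makes this aryl group a poor cation-stabilising group for step 11, and is removed by LiAlH4 in the last step.

**Step 5**
Reactants: 7 4-formyl-2-methoxyphenyl pivalate
Product: 8 4-(hydroxymethyl)-2-methoxyphenyl pivalate
Conditions: NaBH4, THF–MeOH, 0 °C
Reagents that add atoms: none
Why: Chemoselective borohydride reduction of the aldehyde, which is far faster than attack on the hindered aryl pivalate at 0 °C.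

**Step 6**
Reactants: 8 4-(hydroxymethyl)-2-methoxyphenyl pivalate
Product: 9 4-(bromomethyl)-2-methoxyphenyl pivalate
Conditions: PBr3, CH2Cl2, 0 °C
Reagents that add atoms: phosphorus tribromide, BrP(Br)Br
Why: Bromination of the benzylic alcohol through its phosphite ester with SN2 displacement by bromide; the acyloxy-substituted benzyl bromide is stable enough to isolate and no acid-sensitive group is present.

**Step 7**
Reactants: 10 (2S,5S)-hexane-2,5-diol
Product: 11 (2S,5S)-hexane-2,5-diyl dimethanesulfonate
Conditions: MsCl, Et3N, CH2Cl2, 0 °C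
Reagents that add atoms: methanesulfonyl chloride, CS(Cl)(=O)=O
Why: O-Sulfonylation of both secondary alcohols with retention, since no C–O bond is broken.

**Step 8**
Reactants: 11 (2S,5S)-hexane-2,5-diyl dimethanesulfonate
Product: 12 (2R,5R)-2,5-dimethylthiolane
Conditions: Na2S·9H2O, DMSO, rt → 40 °C
Reagents that add atoms: sodium sulfide, [Na+].[Na+].[S-2]
Why: Double SN2 thioetherification, in which sulfide displaces one mesylate and the resulting thiolate closes the five-membered ring on the second, each with inversion, so the (2S,5S)-diol gives the C2-symmetric trans-(2R,5R)-thiolane.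

**Step 9**
Reactants: 9 4-(bromomethyl)-2-methoxyphenyl pivalate; 12 (2R,5R)-2,5-dimethylthiolane
Product: 13 (2R,5R)-1-[3-methoxy-4-(pivaloyloxy)benzyl]-2,5-dimethylthiolan-1-ium tetrafluoroborate
Conditions: AgBF4, CH2Cl2, 0 °C → rt, dark
Reagents that add atoms: silver tetrafluoroborate, [Ag+].F[B-](F)(F)F
Why: Silver-assisted S-alkylation of the hindered sulfide by the benzylic bromide, driven by precipitation of AgBr and giving a salt with a non-nucleophilic counter-ion; the C2 symmetry of the thiolane makes both sulfur lone pairs equivalent, so a single sulfonium salt forms and sulfur is not a stereocentre.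

**Step 10**
Reactants: 13 (2R,5R)-1-[3-methoxy-4-(pivaloyloxy)benzyl]-2,5-dimethylthiolan-1-ium tetrafluoroborate; 5 dimethyl (E)-2-[3-methoxy-4-(methoxymethoxy)benzoyl]but-2-enedioate
Product: 16 dimethyl (2R,3R)-5-[3-methoxy-4-(methoxymethoxy)phenyl]-2-[3-methoxy-4-(pivaloyloxy)phenyl]-2,3-dihydrofuran-3,4-dicarboxylate, via sulfonium benzylide 14 (not isolated), via anti betaine 15 (not isolated)
Conditions: Cs2CO3, MeCN–CH2Cl2, −30 → 0 °C (base added last to 13 and 5)
Reagents that add atoms: none
Why: Cs2CO3 deprotonates 13 to the semi-stabilised benzylic ylide 14, whose carbon adds to C3 of 5, the only position that gives the doubly stabilised β-keto ester enolate, to form betaine 15 (bond C2–C3); after rotation about C2–C3 the enolate oxygen displaces the neutral thiolane at C2 with inversion (bond O1–C2). The closest known reaction type is the formal (4+1) annulation of sulfonium ylides with alkylidene β-dicarbonyl compounds to trans-2,3-dihydrofurans. The single ring (O1, C2–C5) closes by 5-exo-tet O-alkylation; a competing 3-exo-tet C-alkylation would give an aroylcyclopropane whose Cloke–Wilson rearrangement leads to the same dihydrofuran with C3 unchanged. C2 is set by the ylide face left open by the C2-symmetric (2R,5R)-thiolane followed by invertive closure, and C3 is set relative to C2 because betaine formation on this stabilised enolate is reversible and the anti betaine, which closes with aryl and ester apart, is the one drained to product (trans). The step needs attack at C3, O- rather than C-alkylation, trans geometry and enantiofacial control, which are secured in turn by the polarisation of the tri-acceptor alkene, the aryl-ketone enolate oxygen and the ease of five- over three-ring closure, the reversible addition, and the chiral sulfide. Compound 5 has no acidic hydrogen and the aryl pivalate is inert to anhydrous carbonate, so the base has no other substrate.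

**Step 11**
Reactants: 16 dimethyl (2R,3R)-5-[3-methoxy-4-(methoxymethoxy)phenyl]-2-[3-methoxy-4-(pivaloyloxy)phenyl]-2,3-dihydrofuran-3,4-dicarboxylate
Product: 19 dimethyl (2R,3R,4R,5R)-5-(4-hydroxy-3-methoxyphenyl)-2-[3-methoxy-4-(pivaloyloxy)phenyl]tetrahydrofuran-3,4-dicarboxylate, via MOM-free dihydrofuran 17 (not isolated), via C5-epimeric tetrahydrofuran 18 (not isolated)
Conditions: Et3SiH, TFA–CH2Cl2 (1:1), 0 °C → rt; then evaporate, TFA–CH2Cl2 (1:4), rt, until the isomer ratio is constant
Reagents that add atoms: none
Why: Ionic hydrogenation of an enol ether, in which TFA first removes the MOM group (17, the methoxymethyl cation being reduced to dimethyl ether) and protonates C4 reversibly so that the C4 ester sits trans to the C3 ester in the 5-(4-hydroxyaryl)oxocarbenium ion, Et3SiH delivers hydride to C5, expected anti to the C4 ester (18), and because only the C5 aryl group is a free p-hydroxyphenyl its benzylic C5–O1 bond ionises and recloses in the acid until C5 sits trans to C4 and C2 (19), while C2 (pivaloyloxyaryl, poor cation) and C3 (no enolisation in acid) keep the configuration set in step 10.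

**Step 12**
Reactants: 19 dimethyl (2R,3R,4R,5R)-5-(4-hydroxy-3-methoxyphenyl)-2-[3-methoxy-4-(pivaloyloxy)phenyl]tetrahydrofuran-3,4-dicarboxylate
Product: 20 (+)-neoolivil, [(2R,3S,4S,5R)-2,5-bis(4-hydroxy-3-methoxyphenyl)tetrahydrofuran-3,4-diyl]dimethanol
Conditions: LiAlH4 (excess), THF, 0 °C → rt; aq. Rochelle salt
Reagents that add atoms: none
Why: Hydride reduction of both methyl esters to primary alcohols with concurrent reductive cleavage of the aryl pivalate; no stereocentre is touched (the C3/C4 descriptors change from R to S only through CIP priority), and the temperature is kept at or below rt so that the p-hydroxybenzylic ethers are not opened.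

**Compound list**
1 | acetovanillone | CC(=O)c1ccc(O)c(OC)c1 | starting material
2 | 1-[3-methoxy-4-(methoxymethoxy)phenyl]ethanone | CC(=O)c1ccc(OCOC)c(OC)c1 | intermediate
3 | methyl 3-[3-methoxy-4-(methoxymethoxy)phenyl]-3-oxopropanoate | COC(=O)CC(=O)c1ccc(OCOC)c(OC)c1 | intermediate
4 | methyl glyoxylate | COC(=O)C=O | starting material
5 | dimethyl (E)-2-[3-methoxy-4-(methoxymethoxy)benzoyl]but-2-enedioate | COC(=O)/C=C(/C(=O)OC)C(=O)c1ccc(OCOC)c(OC)c1 | intermediate
6 | vanillin | COc1cc(C=O)ccc1O | starting material
7 | 4-formyl-2-methoxyphenyl pivalate | COc1cc(C=O)ccc1OC(=O)C(C)(C)C | intermediate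
8 | 4-(hydroxymethyl)-2-methoxyphenyl pivalate | COc1cc(CO)ccc1OC(=O)C(C)(C)C | intermediate
9 | 4-(bromomethyl)-2-methoxyphenyl pivalate | COc1cc(CBr)ccc1OC(=O)C(C)(C)C | intermediate
10 | (2S,5S)-hexane-2,5-diol | C[C@H](O)CC[C@H](C)O | starting material
11 | (2S,5S)-hexane-2,5-diyl dimethanesulfonate | C[C@H](OS(C)(=O)=O)CC[C@H](C)OS(C)(=O)=O | intermediate
12 | (2R,5R)-2,5-dimethylthiolane | C[C@@H]1CC[C@@H](C)S1 | intermediate
13 | (2R,5R)-1-[3-methoxy-4-(pivaloyloxy)benzyl]-2,5-dimethylthiolan-1-ium tetrafluoroborate | C[C@@H]1CC[C@@H](C)[S+]1Cc1ccc(OC(=O)C(C)(C)C)c(OC)c1.F[B-](F)(F)F | intermediate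
14 | (2R,5R)-2,5-dimethylthiolanium [3-methoxy-4-(pivaloyloxy)phenyl]methylide | C[C@@H]1CC[C@@H](C)[S+]1[CH-]c1ccc(OC(=O)C(C)(C)C)c(OC)c1 | intermediate
15 | anti betaine: sulfonium enolate from addition of the ylide carbon to C3 of 5 (C2 and C3 as required for 16, inversion at C2 on closure) | C[C@@H]1CC[C@@H](C)[S+]1[C@H](c1ccc(OC(=O)C(C)(C)C)c(OC)c1)[C@H](C(=O)OC)C(C(=O)OC)=C([O-])c1ccc(OCOC)c(OC)c1 | intermediate
16 | dimethyl (2R,3R)-5-[3-methoxy-4-(methoxymethoxy)phenyl]-2-[3-methoxy-4-(pivaloyloxy)phenyl]-2,3-dihydrofuran-3,4-dicarboxylate | COc1cc([C@@H]2OC(c3ccc(OCOC)c(OC)c3)=C(C(=O)OC)[C@H]2C(=O)OC)ccc1OC(=O)C(C)(C)C | intermediate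
17 | dimethyl (2R,3R)-5-(4-hydroxy-3-methoxyphenyl)-2-[3-methoxy-4-(pivaloyloxy)phenyl]-2,3-dihydrofuran-3,4-dicarboxylate | COc1cc([C@@H]2OC(c3ccc(O)c(OC)c3)=C(C(=O)OC)[C@H]2C(=O)OC)ccc1OC(=O)C(C)(C)C | intermediate
18 | dimethyl (2R,3R,4R,5S)-5-(4-hydroxy-3-methoxyphenyl)-2-[3-methoxy-4-(pivaloyloxy)phenyl]tetrahydrofuran-3,4-dicarboxylate (2,5-cis, 4,5-cis) | COc1cc([C@@H]2O[C@H](c3ccc(O)c(OC)c3)[C@H](C(=O)OC)[C@H]2C(=O)OC)ccc1OC(=O)C(C)(C)C | intermediate
19 | dimethyl (2R,3R,4R,5R)-5-(4-hydroxy-3-methoxyphenyl)-2-[3-methoxy-4-(pivaloyloxy)phenyl]tetrahydrofuran-3,4-dicarboxylate (all-trans) | COc1cc([C@@H]2O[C@@H](c3ccc(O)c(OC)c3)[C@H](C(=O)OC)[C@H]2C(=O)OC)ccc1OC(=O)C(C)(C)C | intermediate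
20 | (+)-neoolivil, [(2R,3S,4S,5R)-2,5-bis(4-hydroxy-3-methoxyphenyl)tetrahydrofuran-3,4-diyl]dimethanol | COc1cc([C@@H]2O[C@@H](c3ccc(O)c(OC)c3)[C@H](CO)[C@H]2CO)ccc1O | target

**Step count**
Total: 12 steps. Longest linear sequence: 7 steps (4, 5, 6, 9, 10, 11, 12, from vanillin).

**Steps most likely to fail**

1. Step 10. Because the betaine forms reversibly on a very stabilised enolate, the sulfide may discriminate poorly between the ylide faces at the ring-closing stage, lowering the enantiomeric purity. C-alkylation may give a cyclopropane that does not rearrange. The ylide may decay by Sommelet–Hauser or Stevens rearrangement before it adds. Prolonged base may open the product by deprotonation at C3 and loss of O1 from C2. The fallback sets out from 3 and 7 and returns at 16. Wittig olefination of 7 with methyl (triphenylphosphoranylidene)acetate (toluene, 80 °C) should give methyl (E)-3-[3-methoxy-4-(pivaloyloxy)phenyl]acrylate F1. Mn(OAc)3·2H2O with catalytic Cu(OAc)2 (AcOH–MeCN, 50 °C) then joins 3 and F1 in the known Mn(III) oxidative radical annulation: the β-keto ester radical adds to the α-carbon of the cinnamate, the benzylic radical is oxidised and the ketone oxygen captures it. This should give the racemic trans-dihydrofuran F2. Preparative chromatography of F2 on a chiral stationary phase gives 16.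

2. Step 11. C-protonation of the deactivated push–pull enol ether may be too slow. Protonation at C4 may occur trans to the C3 ester, which the acid cannot correct and which would lead to the 2,5-cis, 3,4-cis isomer. During the C5 equilibration the ring-opened benzylic cation may be captured by hydride (reductive ring opening), may lose the C4 proton to an arylidene succinate, or may undergo Friedel–Crafts cyclisation instead of reclosing. The fallback sets out from 16 and returns at 20. Hydrogenation over 5% Rh/Al2O3 (H2, 1–4 atm, EtOAc) adds H2 syn, expected anti to the C3 ester, to give the 2,3-trans-3,4-cis-4,5-cis tetrahydrofuran F3; any isomer from the other face is removed by chromatography. NaOMe in MeOH (rt) epimerises C4 to the all-trans arrangement, the 2,5-trans aryl groups being fixed under base, and removes the pivalate, giving the mono-MOM all-trans diester F4. HCl (cat.) in MeOH (rt) removes the MOM group to give the bis-phenol all-trans diester F5. LiAlH4 in THF as in step 12 reduces F5 to 20.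

3. Step 3. A second molecule of 3 may add to the very electrophilic product, the amine catalyst may add to it, or the glyoxylate may oligomerise or hydrate, so that the alkene is not obtained cleanly. The fallback sets out from 3 and returns at 5. C-Alkylation of 3 with methyl bromoacetate (K2CO3, acetone) gives dimethyl 2-[3-methoxy-4-(methoxymethoxy)benzoyl]butanedioate F6. Selenenylation (PhSeCl, pyridine, CH2Cl2) gives dimethyl 2-[3-methoxy-4-(methoxymethoxy)benzoyl]-2-(phenylselanyl)butanedioate F7. Oxidation with H2O2 (CH2Cl2, 0 °C) and selenoxide syn-elimination, for which only the CH2CO2Me hydrogens are available, gives 5.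

**Further compounds**
F1 | step 10 | methyl (E)-3-[3-methoxy-4-(pivaloyloxy)phenyl]acrylate | COC(=O)/C=C/c1ccc(OC(=O)C(C)(C)C)c(OC)c1
F2 | step 10 | rac-dimethyl (2R*,3R*)-5-[3-methoxy-4-(methoxymethoxy)phenyl]-2-[3-methoxy-4-(pivaloyloxy)phenyl]-2,3-dihydrofuran-3,4-dicarboxylate (racemate of 16, relative configuration shown) | COc1cc([C@@H]2OC(c3ccc(OCOC)c(OC)c3)=C(C(=O)OC)[C@H]2C(=O)OC)ccc1OC(=O)C(C)(C)C
F3 | step 11 | dimethyl (2R,3R,4S,5R)-5-[3-methoxy-4-(methoxymethoxy)phenyl]-2-[3-methoxy-4-(pivaloyloxy)phenyl]tetrahydrofuran-3,4-dicarboxylate | COc1cc([C@@H]2O[C@@H](c3ccc(OCOC)c(OC)c3)[C@@H](C(=O)OC)[C@H]2C(=O)OC)ccc1OC(=O)C(C)(C)C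
F4 | step 11 | dimethyl (2R,3R,4R,5R)-2-(4-hydroxy-3-methoxyphenyl)-5-[3-methoxy-4-(methoxymethoxy)phenyl]tetrahydrofuran-3,4-dicarboxylate | COc1cc([C@@H]2O[C@@H](c3ccc(OCOC)c(OC)c3)[C@H](C(=O)OC)[C@H]2C(=O)OC)ccc1O
F5 | step 11 | dimethyl (2R,3R,4R,5R)-2,5-bis(4-hydroxy-3-methoxyphenyl)tetrahydrofuran-3,4-dicarboxylate | COc1cc([C@@H]2O[C@@H](c3ccc(O)c(OC)c3)[C@H](C(=O)OC)[C@H]2C(=O)OC)ccc1O
F6 | step 3 | dimethyl 2-[3-methoxy-4-(methoxymethoxy)benzoyl]butanedioate (racemic) | COC(=O)CC(C(=O)OC)C(=O)c1ccc(OCOC)c(OC)c1
F7 | step 3 | dimethyl 2-[3-methoxy-4-(methoxymethoxy)benzoyl]-2-(phenylselanyl)butanedioate (racemic) | COC(=O)CC([Se]c1ccccc1)(C(=O)OC)C(=O)c1ccc(OCOC)c(OC)c1
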